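The isomerisation of target has a higher activation energy, 105 kJ mol⁻¹, than any step of the catalyst cycle, so you cannot assume that the hottest flask holds the most target. The flasks differ in temperature:

| flask | starting material | partner | free catalyst | temperature | time |
|---|---|---|---|---|---|
| south-east | 1.0 M | 1.30 equiv | 0.2 mol% | 125 °C | 10 s |
| east | 1.0 M | 1.30 equiv | 0.2 mol% | 110 °C | 10 s |
| south | 1.0 M | 1.30 equiv | 0.2 mol% | 140 °C | 10 s |

- which flask leads in amount of target, in percent of the starting material charged ("all alike" within 1.5 percentage points) (south-east / east / south / all alike)
- how much target is there at the end, in percent of the starting material charged: south-east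
- how much target is there at the end, in percent of the starting material charged: east
- how much target is there at the end, in percent of the starting material charged: south

- percent here means starting material units held: one self-condensation product counts as two
- what is said of target includes crystals
- two of one species on the left: rate k times its square, two consumed each time
- crystals is a solid; its amount is given per volume of the solution
- the list of constants is for 110 °C, to be carried to other temperatures by the activation energies and enthalpies

    starting material + catalyst intermediate B ⇌ catalyst intermediate C (K1 = 78 M⁻¹, k1 = 72 M⁻¹ s⁻¹, Ea1 = 43.0 kJ mol⁻¹, ΔH1 = −7.00 kJ mol⁻¹)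
    crystals ⇌ target, rate k2*(cs2 - [target]) while solid is left; crystals form when [target] > cs2 (cs2 = 0.74 M, k2 = 1.8 s⁻¹)
    2 starting material → self-condensation product (k3 = 2.8 × 10⁻⁵ M⁻¹ s⁻¹, Ea3 = 107 kJ mol⁻¹)
    target ⇌ isomer of the product (K4 = 4.6, k4 = 0.081 s⁻¹, Ea4 = 105 kJ mol⁻¹, ΔH4 = 6.00 kJ mol⁻¹)
    partner + free catalyst → catalyst intermediate A (k5 = 350 M⁻¹ s⁻¹, Ea5 = 42.0 kJ mol⁻¹)
    catalyst intermediate A → catalyst intermediate B (k6 = 4900 s⁻¹, Ea6 = 54.0 kJ mol⁻¹)
    catalyst intermediate D → free catalyst + target (k7 = 3500 s⁻¹, Ea7 = 56.0 kJ mol⁻¹)
    catalyst intermediate C ⇌ catalyst intermediate D (K8 = 2.0, k8 = 16 s⁻¹, Ea8 = 94.0 kJ mol⁻¹, ΔH8 = −19.0 kJ mol⁻¹)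
    (constants at 110 °C)

One thing looks wrong at first. The release of target from catalyst intermediate D has a rate constant 43200 times that of the isomerisation, which makes the isomerisation look like a detail. Yet in the east flask its relaxation time, which I call the clock and which is the reciprocal of the forward and backward rate constants added together, is 10.1 s, about the 10 s of the run.

The two numbers go together because the catalyst forms are 0.2 mol% of the charge, so the large constants act on very little. In the east flask, even with all the catalyst held as catalyst intermediate C, the passage to catalyst intermediate D delivers at most 0.0320 s⁻¹ of the charge. Over the run, the east flask's cap on what passes through is 32.0% of the charge.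

So hold the clock against the run. Scaling the east constants to the south flask with the factor 3.4, raised to the ratio of the energies, gives a clock of 0.948 s, much shorter than the run, and an equilibrium constant of 5.27. The south flask should therefore sit near its target share of 0.159, the fraction of target plus isomer that is target once the two have equilibrated. If target plus isomer were the whole charge, that would be 15.9% of the charge. The east flask should stay under its cap and be partly drained. South-east lies between them in temperature, and I put the lead there as a judgement, without a number.

The forecast gave 21.5% for south-east, 17% for east and 17.5% for south, a pattern that “puts the peak at the middle temperature”. The flasks end at 21.9%, 16.9% and 17.6%, so south-east leads.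

At 10.0 s, target over target plus isomer reads 0.698 in east, 0.388 in south-east and 0.197 in south, the last still above the reckoned 0.159. Target plus isomer reads 24.2% in east, inside the cap, 56.4% in south-east and 89.3% in south. Now take a neighbour of south with 0.330 equiv of partner, the limiting reagent, which stands at 0% at the end: target plus isomer can equal that charge, so the share gives 5.25%. The computed flask holds 5.27% target.

The numbers belong to no real substance, and the outcome is calculated.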